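**Retrosynthetic overview**
1. Target 28 ⇒ silyl-protected (S)-hydroxy acid 25 + allylic alcohol 20 (ester C–O); 20 ⇒ trisubstituted alkene 18 by a singlet-oxygen ene reaction (C3–O bond, exocyclic methylene).
2. Key step: the lactone C–O bond of oxaspirolactone 18 is closed last on hydroxy keto acid 16 under acyl-transfer control, which fixes the ketal carbon without acid.
3. 16 ⇒ spiro γ-lactone 12 + diallyl (R)-methylsuccinate 14 (Claisen acylation, then decarboxylation).
4. 12 ⇒ bicyclic ester 9 (face-selective enolate alkylation builds quaternary C6; reduction and lactonisation); 9 ⇒ (R)-carvone 1 (Criegee C–O, Johnson–Claisen, 4-exo-tet alkylation).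
5. Ring order: cyclohexene (from carvone) → cyclobutane (step 6) → oxolane, first as a lactone (step 8) → butyrolactone and spiro-ketal (step 11).

Convention: pinane numbering is used for the bicycle (C1, C5 bridgeheads; C2–C4 three-carbon bridge; C6 substituted one-carbon bridge; C7 CH2 bridge); syn and anti at C6 refer to the C2–C4 bridge.
Assumption: the spiro-ketal carbon and the pinene-type alkenes do not survive protic acid, so nothing more acidic than pyridine-buffered HF·pyridine is used after step 6.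

**Step 1**
Reactants: 1 (R)-(−)-carvone
Product: 3 (1R)-4-methyl-5-oxocyclohex-3-en-1-yl acetate, via methoxy hydroperoxide 2 (not isolated)
Conditions: O3, CH2Cl2–MeOH (5:1), −78 °C; then Ac2O, Et3N, DMAP (cat.), −78 → 0 °C
Reagents that add atoms: ozone ([O-][O+]=O); methanol (CO)
Why: Ozonolysis–Criegee rearrangement (Schreiber): only the electron-rich isopropenyl group is ozonised, the carbonyl oxide is trapped by MeOH, and on O-acetylation the ring carbon migrates to oxygen with retention, so the old C5 of carvone keeps its configuration (the acetyl group of 3 is the former C–CH3 unit of the isopropenyl group).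

**Step 2**
Reactants: 3 (1R)-4-methyl-5-oxocyclohex-3-en-1-yl acetate
Product: 4 (1R,5R)-5-hydroxy-4-methylcyclohex-3-en-1-yl acetate (OH cis to OAc)
Conditions: NaBH4, CeCl3·7H2O, MeOH, −78 °C
Reagents that add atoms: none
Why: Luche 1,2-reduction; axial hydride delivery gives the cis allylic alcohol, as in carvone → cis-carveol, and the acetate survives at −78 °C.

**Step 3**
Reactants: 4 (1R,5R)-5-hydroxy-4-methylcyclohex-3-en-1-yl acetate
Product: 6 ethyl 2-[(1R,5S)-5-acetoxy-2-methylcyclohex-2-en-1-yl]acetate, via ketene acetal 5 (not isolated)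
Conditions: MeC(OEt)3 (6 equiv), EtCO2H (cat.), 140 °C, EtOH distilled off
Reagents that add atoms: triethyl orthoacetate (CCOC(C)(OCC)OCC)
Why: Johnson–Claisen [3,3] rearrangement; it is suprafacial, so the CH2CO2Et arm is delivered to the former enone β-carbon on the face the oxygen leaves (cis to OAc) and the alkene moves to the position of the later pinene-type double bond.

**Step 4**
Reactants: 6 ethyl 2-[(1R,5S)-5-acetoxy-2-methylcyclohex-2-en-1-yl]acetate
Product: 7 ethyl 2-[(1R,5S)-5-hydroxy-2-methylcyclohex-2-en-1-yl]acetate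
Conditions: K2CO3 (0.2 equiv), EtOH, rt; neutralise before concentration
Reagents that add atoms: none
Why: Base-catalysed transesterification removes the secondary acetate, while ethanol as solvent keeps the ethyl ester and suppresses closure to the bridged lactone.

**Step 5**
Reactants: 7 ethyl 2-[(1R,5S)-5-hydroxy-2-methylcyclohex-2-en-1-yl]acetate
Product: 8 ethyl 2-[(1S,5R)-5-bromo-2-methylcyclohex-2-en-1-yl]acetate (Br trans to the acetate arm)
Conditions: CBr4, PPh3, CH2Cl2, 0 °C
Reagents that add atoms: carbon tetrabromide (BrC(Br)(Br)Br)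
Why: Appel bromination proceeds by SN2 inversion, which puts the leaving group on the face opposite the arm as needed for backside ring closure.

**Step 6**
Reactants: 8 ethyl 2-[(1S,5R)-5-bromo-2-methylcyclohex-2-en-1-yl]acetate
Product: 9 ethyl (1R,5S)-2-methylbicyclo[3.1.1]hept-2-ene-6-carboxylate (both C6 epimers)
Conditions: KN(SiMe3)2, THF, −78 °C → rt
Reagents that add atoms: none
Why: Intramolecular 4-exo-tet ester-enolate alkylation (Thomas–Fallis/Stork-type cyclobutane closure); allylic 1,2-strain holds the arm pseudo-axial, and inversion at C–Br gives the cis-1,3 bridge, so both bridgeheads follow from the Claisen-derived stereocentre.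

**Step 7**
Reactants: 9 ethyl (1R,5S)-2-methylbicyclo[3.1.1]hept-2-ene-6-carboxylate
Product: 10 ethyl (1S,5S,6S)-6-(2-tert-butoxy-2-oxoethyl)-2-methylbicyclo[3.1.1]hept-2-ene-6-carboxylate (CO2Et syn, CH2CO2t-Bu anti)
Conditions: LiN(i-Pr)2, THF, −78 °C; BrCH2CO2t-Bu, −78 → 0 °C
Reagents that add atoms: tert-butyl bromoacetate (CC(C)(C)OC(=O)CBr)
Why: Ester-enolate alkylation; the electrophile should enter the exocyclic enolate from the CH2-bridge face, anti to the larger three-carbon bridge, which sets quaternary C6 with the ester (future CH2–O) syn.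

**Step 8**
Reactants: 10 ethyl (1S,5S,6S)-6-(2-tert-butoxy-2-oxoethyl)-2-methylbicyclo[3.1.1]hept-2-ene-6-carboxylate
Product: 12 (1S,5S,6S)-2-methylspiro[bicyclo[3.1.1]hept-2-ene-6,3′-oxolan]-5′-one, via hydroxy tert-butyl ester 11 (not isolated)
Conditions: LiBH4, THF–MeOH (cat.), 0 → 40 °C
Reagents that add atoms: none
Why: Chemoselective borohydride reduction of the ethyl ester (tert-butyl esters are inert to LiBH4), after which the neopentyl alkoxide closes 5-exo-trig onto the tert-butyl ester, giving the future oxolane ring as a γ-lactone.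

**Step 9**
Reactants: 13 (R)-2-methylsuccinic acid
Product: 14 diallyl (R)-2-methylsuccinate
Conditions: allyl alcohol, TsOH (cat.), PhMe, reflux (Dean–Stark)
Reagents that add atoms: allyl alcohol (C=CCO)
Why: Fischer esterification; acidic conditions do not epimerise the α-methyl centre, which becomes the lactone α-carbon of the target.

**Step 10**
Reactants: 12 (1S,5S,6S)-2-methylspiro[bicyclo[3.1.1]hept-2-ene-6,3′-oxolan]-5′-one; 14 diallyl (R)-2-methylsuccinate
Product: 16 (2R)-5-[(1S,5S,6S)-6-(hydroxymethyl)-2-methylbicyclo[3.1.1]hept-2-en-6-yl]-2-methyl-4-oxopentanoic acid (handled as its morpholinium salt), via keto diester 15 (not isolated)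
Conditions: 14 (2.2 equiv), LiN(i-Pr)2 (2.2 equiv), THF, −78 °C; then 12, −78 → −40 °C; AcOH; then Pd(PPh3)4 (5 mol %), morpholine, THF, rt
Reagents that add atoms: none
Why: Crossed Claisen acylation of the kinetic CH2-enolate of 14 by the lactone, then zerovalent-palladium deallylation (Tsuji–Kunz) with spontaneous decarboxylation of the β-keto acid; conditions stay non-acidic, and the methyl stereocentre is not the enolised carbon.

**Step 11**
Reactants: 16 (2R)-5-[(1S,5S,6S)-6-(hydroxymethyl)-2-methylbicyclo[3.1.1]hept-2-en-6-yl]-2-methyl-4-oxopentanoic acid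
Product: 18 (1S,5S,6S,5′R,4″R)-2,4″-dimethyldispiro[bicyclo[3.1.1]hept-2-ene-6,3′-oxolane-5′,2″-oxolan]-5″-one, via mixed pivalic anhydride 17 (not isolated)
Conditions: Piv2O (1.2 equiv), benzotetramisole (10 mol %, whichever enantiomer leads to the 5′R ketal), i-Pr2NEt (2.5 equiv), CH2Cl2 (0.01 M), −20 °C
Reagents that add atoms: none
Why: Proposed new method: acyl-transfer-catalysed dynamic kinetic spirolactonisation — the carboxylate is activated through the mixed pivalic anhydride as a chiral acyl isothiouronium, the CH2OH/ketone pair equilibrates rapidly between the two epimeric cyclic hemiketals, and only the hemiketal whose tertiary OH reaches the acyl carbon with the α-methyl and the ring CH2 both pseudo-equatorial closes irreversibly (Curtin–Hammett), forming the lactone C–O bond and fixing the (R)-ketal carbon under base where neither the spiro centre nor the pinene-type alkene can equilibrate. The matched catalyst enantiomer would be identified by screening both antipodes. Closest known reactions are isothiourea/Piv2O esterification and kinetic resolution of α-branched acids (Shiina–Birman) and DKR acylation of lactols.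

**Step 12**
Reactants: 18 (1S,5S,6S,5′R,4″R)-2,4″-dimethyldispiro[bicyclo[3.1.1]hept-2-ene-6,3′-oxolane-5′,2″-oxolan]-5″-one
Product: 20 (1R,3S,5R,6S,5′R,4″R)-3-hydroxy-4″-methyl-2-methylidenedispiro[bicyclo[3.1.1]heptane-6,3′-oxolane-5′,2″-oxolan]-5″-one, via allylic hydroperoxide 19 (not isolated)
Conditions: O2, tetraphenylporphyrin (cat.), visible light, CH2Cl2, 0 °C; then PPh3
Reagents that add atoms: oxygen (O=O)
Why: Schenck ene reaction of singlet oxygen, as in α-pinene → trans-pinocarveol: oxygen adds to C3 from the face anti to the C6 bridge (the syn CH2–O shields the other face) with hydrogen taken from the vinylic methyl, giving the exocyclic methylene and the C3 stereocentre; the hydroperoxide is then reduced.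

**Step 13**
Reactants: 21 methyl 2,2-dimethyl-3-oxobutanoate
Product: 22 methyl (3S)-3-hydroxy-2,2-dimethylbutanoate
Conditions: H2 (50 atm), RuBr2[(S)-BINAP] (0.1 mol %), MeOH, 50 °C
Reagents that add atoms: none
Why: Noyori asymmetric hydrogenation of a β-keto ester; the (S)-BINAP catalyst gives the (S)-carbinol, the same sense as methyl acetoacetate.

**Step 14**
Reactants: 22 methyl (3S)-3-hydroxy-2,2-dimethylbutanoate
Product: 23 (3S)-3-hydroxy-2,2-dimethylbutanoic acid
Conditions: LiOH, THF–MeOH–H2O, 50 °C; then HCl (aq.)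
Reagents that add atoms: lithium hydroxide ([Li+].[OH-])
Why: Saponification of the hindered ester; with a quaternary α-carbon nothing can epimerise or eliminate.

**Step 15**
Reactants: 23 (3S)-3-hydroxy-2,2-dimethylbutanoic acid
Product: 25 (3S)-3-[(tert-butyldimethylsilyl)oxy]-2,2-dimethylbutanoic acid, via bis-silyl derivative 24 (not isolated)
Conditions: TBSOTf (2.2 equiv), 2,6-lutidine, CH2Cl2, 0 °C; then K2CO3 (cat.), MeOH–H2O
Reagents that add atoms: tert-butyldimethylsilyl triflate (CC(C)(C)[Si](C)(C)OS(=O)(=O)C(F)(F)F)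
Why: Silylation of both OH and CO2H, then selective solvolysis of the labile silyl ester, leaves the hindered secondary silyl ether.

**Step 16**
Reactants: 20 (1R,3S,5R,6S,5′R,4″R)-3-hydroxy-4″-methyl-2-methylidenedispiro[bicyclo[3.1.1]heptane-6,3′-oxolane-5′,2″-oxolan]-5″-one; 25 (3S)-3-[(tert-butyldimethylsilyl)oxy]-2,2-dimethylbutanoic acid
Product: 27 (1R,3S,5R,6S,5′R,4″R)-4″-methyl-2-methylidene-5″-oxodispiro[bicyclo[3.1.1]heptane-6,3′-oxolane-5′,2″-oxolan]-3-yl (3S)-3-[(tert-butyldimethylsilyl)oxy]-2,2-dimethylbutanoate, via mixed aryl anhydride 26 (not isolated)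
Conditions: 25, 2,4,6-Cl3C6H2COCl, Et3N, PhMe, rt; then 20, DMAP, 60 °C
Reagents that add atoms: none
Why: Yamaguchi esterification, suited to an α-quaternary acid and a secondary allylic alcohol; the carbinol C–O bond is not broken, so C3 is retained.

**Step 17**
Reactants: 27 (1R,3S,5R,6S,5′R,4″R)-4″-methyl-2-methylidene-5″-oxodispiro[bicyclo[3.1.1]heptane-6,3′-oxolane-5′,2″-oxolan]-3-yl (3S)-3-[(tert-butyldimethylsilyl)oxy]-2,2-dimethylbutanoate
Product: 28 (1R,3S,5R,6S,5′R,4″R)-4″-methyl-2-methylidene-5″-oxodispiro[bicyclo[3.1.1]heptane-6,3′-oxolane-5′,2″-oxolan]-3-yl (3S)-3-hydroxy-2,2-dimethylbutanoate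
Conditions: HF·pyridine, excess pyridine, THF, 0 °C → rt
Reagents that add atoms: none
Why: Fluoride desilylation under pyridine buffering, mild enough for the spiro-ketal lactone, the allylic ester and the exocyclic alkene.

**Compound list**
1 | (R)-(−)-carvone, (5R)-2-methyl-5-(prop-1-en-2-yl)cyclohex-2-en-1-one | CC(=C)[C@@H]1CC=C(C)C(=O)C1 | starting material
2 | (5R)-5-(1-hydroperoxy-1-methoxyethyl)-2-methylcyclohex-2-en-1-one (side-chain epimers) | COC(C)(OO)[C@@H]1CC=C(C)C(=O)C1 | intermediate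
3 | (1R)-4-methyl-5-oxocyclohex-3-en-1-yl acetate | CC(=O)O[C@@H]1CC=C(C)C(=O)C1 | intermediate
4 | (1R,5R)-5-hydroxy-4-methylcyclohex-3-en-1-yl acetate (cis) | CC(=O)O[C@@H]1CC=C(C)[C@H](O)C1 | intermediate
5 | (1R,5R)-5-[(1-ethoxyethenyl)oxy]-4-methylcyclohex-3-en-1-yl acetate | CC(=O)O[C@@H]1CC=C(C)[C@H](OC(=C)OCC)C1 | intermediate
6 | ethyl 2-[(1R,5S)-5-acetoxy-2-methylcyclohex-2-en-1-yl]acetate (cis) | CC(=O)O[C@@H]1C[C@H](CC(=O)OCC)C(C)=CC1 | intermediate
7 | ethyl 2-[(1R,5S)-5-hydroxy-2-methylcyclohex-2-en-1-yl]acetate (cis) | O[C@@H]1C[C@H](CC(=O)OCC)C(C)=CC1 | intermediate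
8 | ethyl 2-[(1S,5R)-5-bromo-2-methylcyclohex-2-en-1-yl]acetate (trans) | Br[C@H]1C[C@H](CC(=O)OCC)C(C)=CC1 | intermediate
9 | ethyl (1R,5S)-2-methylbicyclo[3.1.1]hept-2-ene-6-carboxylate (C6 epimers) | CCOC(=O)C1[C@H]2C[C@@H]1CC=C2C | intermediate
10 | ethyl (1S,5S,6S)-6-(2-tert-butoxy-2-oxoethyl)-2-methylbicyclo[3.1.1]hept-2-ene-6-carboxylate (ester syn) | CCOC(=O)[C@]1(CC(=O)OC(C)(C)C)[C@H]2C[C@@H]1CC=C2C | intermediate
11 | tert-butyl 2-[(1S,5S,6S)-6-(hydroxymethyl)-2-methylbicyclo[3.1.1]hept-2-en-6-yl]acetate | OC[C@]1(CC(=O)OC(C)(C)C)[C@H]2C[C@@H]1CC=C2C | intermediate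
12 | (1S,5S,6S)-2-methylspiro[bicyclo[3.1.1]hept-2-ene-6,3′-oxolan]-5′-one (ring CH2–O syn) | O=C1C[C@@]2(CO1)[C@H]3C[C@@H]2CC=C3C | intermediate
13 | (R)-2-methylsuccinic acid | C[C@H](CC(=O)O)C(=O)O | starting material
14 | diallyl (R)-2-methylsuccinate | C[C@H](CC(=O)OCC=C)C(=O)OCC=C | intermediate
15 | bis(prop-2-enyl) (3R)-2-{2-[(1S,5S,6S)-6-(hydroxymethyl)-2-methylbicyclo[3.1.1]hept-2-en-6-yl]acetyl}-3-methylbutanedioate (C2 epimers) | OC[C@]1(CC(=O)C(C(=O)OCC=C)[C@@H](C)C(=O)OCC=C)[C@H]2C[C@@H]1CC=C2C | intermediate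
16 | (2R)-5-[(1S,5S,6S)-6-(hydroxymethyl)-2-methylbicyclo[3.1.1]hept-2-en-6-yl]-2-methyl-4-oxopentanoic acid | OC[C@]1(CC(=O)C[C@@H](C)C(=O)O)[C@H]2C[C@@H]1CC=C2C | intermediate
17 | mixed anhydride of 16 with pivalic acid | OC[C@]1(CC(=O)C[C@@H](C)C(=O)OC(=O)C(C)(C)C)[C@H]2C[C@@H]1CC=C2C | intermediate
18 | (1S,5S,6S,5′R,4″R)-2,4″-dimethyldispiro[bicyclo[3.1.1]hept-2-ene-6,3′-oxolane-5′,2″-oxolan]-5″-one | CC1=CC[C@H]2C[C@@H]1[C@@]21CO[C@@]2(C[C@@H](C)C(=O)O2)C1 | intermediate
19 | (1R,3S,5R,6S,5′R,4″R)-3-hydroperoxy-4″-methyl-2-methylidenedispiro[bicyclo[3.1.1]heptane-6,3′-oxolane-5′,2″-oxolan]-5″-one | C=C1[C@@H](OO)C[C@H]2C[C@@H]1[C@@]21CO[C@@]2(C[C@@H](C)C(=O)O2)C1 | intermediate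
20 | (1R,3S,5R,6S,5′R,4″R)-3-hydroxy-4″-methyl-2-methylidenedispiro[bicyclo[3.1.1]heptane-6,3′-oxolane-5′,2″-oxolan]-5″-one (OH anti to C6) | C=C1[C@@H](O)C[C@H]2C[C@@H]1[C@@]21CO[C@@]2(C[C@@H](C)C(=O)O2)C1 | intermediate
21 | methyl 2,2-dimethyl-3-oxobutanoate | COC(=O)C(C)(C)C(C)=O | starting material
22 | methyl (3S)-3-hydroxy-2,2-dimethylbutanoate | COC(=O)C(C)(C)[C@H](C)O | intermediate
23 | (3S)-3-hydroxy-2,2-dimethylbutanoic acid | OC(=O)C(C)(C)[C@H](C)O | intermediate
24 | tert-butyldimethylsilyl (3S)-3-[(tert-butyldimethylsilyl)oxy]-2,2-dimethylbutanoate | CC(C)(C)[Si](C)(C)OC(=O)C(C)(C)[C@H](C)O[Si](C)(C)C(C)(C)C | intermediate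
25 | (3S)-3-[(tert-butyldimethylsilyl)oxy]-2,2-dimethylbutanoic acid | OC(=O)C(C)(C)[C@H](C)O[Si](C)(C)C(C)(C)C | intermediate
26 | (3S)-3-[(tert-butyldimethylsilyl)oxy]-2,2-dimethylbutanoic 2,4,6-trichlorobenzoic anhydride | O=C(OC(=O)C(C)(C)[C@H](C)O[Si](C)(C)C(C)(C)C)c1c(Cl)cc(Cl)cc1Cl | intermediate
27 | (1R,3S,5R,6S,5′R,4″R)-4″-methyl-2-methylidene-5″-oxodispiro[bicyclo[3.1.1]heptane-6,3′-oxolane-5′,2″-oxolan]-3-yl (3S)-3-[(tert-butyldimethylsilyl)oxy]-2,2-dimethylbutanoate | C=C1[C@@H](OC(=O)C(C)(C)[C@H](C)O[Si](C)(C)C(C)(C)C)C[C@H]2C[C@@H]1[C@@]21CO[C@@]2(C[C@@H](C)C(=O)O2)C1 | intermediate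
28 | (1R,3S,5R,6S,5′R,4″R)-4″-methyl-2-methylidene-5″-oxodispiro[bicyclo[3.1.1]heptane-6,3′-oxolane-5′,2″-oxolan]-3-yl (3S)-3-hydroxy-2,2-dimethylbutanoate | C=C1[C@@H](OC(=O)C(C)(C)[C@H](C)O)C[C@H]2C[C@@H]1[C@@]21CO[C@@]2(C[C@@H](C)C(=O)O2)C1 | target

**Step count**
Total: 17 steps. Longest linear sequence: 13 steps (steps 1–8, 10, 11, 12, 16, 17, from carvone).

**Three steps most likely to fail**

Step 6 (4-exo-tet closure; elimination of HBr or O-alkylation may compete). The fallback sets out from 8 and comes back at 9. The lithium enolate of 8 is C-acylated with ethyl chloroformate at −78 °C to give diethyl 2-[(1R,5R)-5-bromo-2-methylcyclohex-2-en-1-yl]propanedioate F1. The softer, less basic malonate anion (NaH, DMF, 60 °C) closes the cyclobutane in the classical cyclobutane-1,1-dicarboxylate manner to diethyl (1S,5S)-2-methylbicyclo[3.1.1]hept-2-ene-6,6-dicarboxylate F2. Krapcho dealkoxycarbonylation (LiCl, wet DMSO, 160 °C) then removes one ester and returns 9.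

Step 7 (facial selectivity at the quaternary C6). The facial bias belongs to the enolate and is the same for any electrophile, so if electrophiles enter syn instead of anti, the order of introducing the two carbons is reversed. The fallback sets out from 9 and comes back at 12.
- The enolate of 9 is alkylated with 4-methoxybenzyl chloromethyl ether to give ethyl (1S,5S,6R)-6-{[(4-methoxyphenyl)methoxy]methyl}-2-methylbicyclo[3.1.1]hept-2-ene-6-carboxylate F3, with the CH2O group now syn.
- Saponification (KOH, aqueous EtOH) gives (1S,5S,6R)-6-{[(4-methoxyphenyl)methoxy]methyl}-2-methylbicyclo[3.1.1]hept-2-ene-6-carboxylic acid F4.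
- Oxalyl chloride converts it into (1S,5S,6R)-6-{[(4-methoxyphenyl)methoxy]methyl}-2-methylbicyclo[3.1.1]hept-2-ene-6-carbonyl chloride F5.
- Trimethylsilyldiazomethane gives 2-diazo-1-[(1S,5S,6R)-6-{[(4-methoxyphenyl)methoxy]methyl}-2-methylbicyclo[3.1.1]hept-2-en-6-yl]ethan-1-one F6.
- Wolff rearrangement (PhCO2Ag, Et3N, aqueous THF; Arndt–Eistert homologation with retention) gives 2-[(1S,5S,6S)-6-{[(4-methoxyphenyl)methoxy]methyl}-2-methylbicyclo[3.1.1]hept-2-en-6-yl]acetic acid F7.
- DDQ in buffered CH2Cl2–water frees 2-[(1S,5S,6S)-6-(hydroxymethyl)-2-methylbicyclo[3.1.1]hept-2-en-6-yl]acetic acid F8, which lactonises on concentration (or with a carbodiimide) to 12.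

Step 11 (the proposed new spirolactonisation; the hemiketal OH may acylate too slowly, or catalyst control may be weak). The fallback uses known chemistry, sets out from 16 and comes back at 18. The salt of 16 is neutralised and stirred with pyridinium p-toluenesulfonate (cat.) and 4 Å molecular sieves in CH2Cl2. This classical dehydrative spiro-ketal lactonisation is thermodynamically controlled and gives 18 together with its ketal epimer (1S,5S,6S,5′S,4″R)-2,4″-dimethyldispiro[bicyclo[3.1.1]hept-2-ene-6,3′-oxolane-5′,2″-oxolan]-5″-one F9. Compound 18 is expected to be the major epimer (ketal oxygen pseudo-axial, methyl and ring CH2 pseudo-equatorial), though the ratio is not known. The epimers are separated by chromatography and F9 is re-equilibrated under the same conditions.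

**Further compounds**
F1 | step 6 | diethyl 2-[(1R,5R)-5-bromo-2-methylcyclohex-2-en-1-yl]propanedioate | Br[C@H]1C[C@H](C(C(=O)OCC)C(=O)OCC)C(C)=CC1
F2 | step 6 | diethyl (1S,5S)-2-methylbicyclo[3.1.1]hept-2-ene-6,6-dicarboxylate | CCOC(=O)C1(C(=O)OCC)[C@H]2C[C@@H]1CC=C2C
F3 | step 7 | ethyl (1S,5S,6R)-6-{[(4-methoxyphenyl)methoxy]methyl}-2-methylbicyclo[3.1.1]hept-2-ene-6-carboxylate | CCOC(=O)[C@@]1(COCc2ccc(OC)cc2)[C@H]2C[C@@H]1CC=C2C
F4 | step 7 | (1S,5S,6R)-6-{[(4-methoxyphenyl)methoxy]methyl}-2-methylbicyclo[3.1.1]hept-2-ene-6-carboxylic acid | OC(=O)[C@@]1(COCc2ccc(OC)cc2)[C@H]2C[C@@H]1CC=C2C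
F5 | step 7 | (1S,5S,6R)-6-{[(4-methoxyphenyl)methoxy]methyl}-2-methylbicyclo[3.1.1]hept-2-ene-6-carbonyl chloride | ClC(=O)[C@@]1(COCc2ccc(OC)cc2)[C@H]2C[C@@H]1CC=C2C
F6 | step 7 | 2-diazo-1-[(1S,5S,6R)-6-{[(4-methoxyphenyl)methoxy]methyl}-2-methylbicyclo[3.1.1]hept-2-en-6-yl]ethan-1-one | [N-]=[N+]=CC(=O)[C@@]1(COCc2ccc(OC)cc2)[C@H]2C[C@@H]1CC=C2C
F7 | step 7 | 2-[(1S,5S,6S)-6-{[(4-methoxyphenyl)methoxy]methyl}-2-methylbicyclo[3.1.1]hept-2-en-6-yl]acetic acid | OC(=O)C[C@@]1(COCc2ccc(OC)cc2)[C@H]2C[C@@H]1CC=C2C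
F8 | step 7 | 2-[(1S,5S,6S)-6-(hydroxymethyl)-2-methylbicyclo[3.1.1]hept-2-en-6-yl]acetic acid | OC(=O)C[C@@]1(CO)[C@H]2C[C@@H]1CC=C2C
F9 | step 11 | (1S,5S,6S,5′S,4″R)-2,4″-dimethyldispiro[bicyclo[3.1.1]hept-2-ene-6,3′-oxolane-5′,2″-oxolan]-5″-one | CC1=CC[C@H]2C[C@@H]1[C@@]21CO[C@]2(C[C@@H](C)C(=O)O2)C1
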